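## Retrosynthetic overview

1. Blepharocalyxin C ⇐ desilylation ⇐ reductive C(sp2)–O opening of a 6‑aryl‑3,4‑dihydro‑2H‑pyran (gives the E‑styrene and the C5′‑OH) ⇐ axial‑selective reduction of ketone 10.
2. The C3–C3′ bond ⇐ silyl enol ether 9 (nucleophile) + 2‑aryl‑dihydropyrylium ion from acetate 8 (electrophile). Both come from the same dihydropyranone 7, so all six stereocentres are relayed from its single stereocentre.
3. 7 ⇐ enantioselective Cu‑catalysed dearomative conjugate addition of ArCH2CH2MgBr to 2‑aryl‑4H‑pyran‑4‑one 4 (key step).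
4. 4 ⇐ 4H‑pyran‑4‑one + ArMgBr (4‑silyloxypyrylium addition, then DDQ re‑aromatisation).
5. Ring order: no ring is built. Both oxacycles are γ‑pyrone rings carried through. The tetrahydropyran is fixed in steps 4 and 6; the second ring acts as a stereochemical template and is opened in step 9.

Assumption: the target is read as the (2S,3S,4S,6S)‑tetrahydropyran (O1, C2‑aryl, C3, C4‑OH axial, C6‑arylethyl; 2,6‑cis, 2,3‑trans) carrying a (3′S,5′S,1′E) side chain at C3. Ar = 4‑(tert‑butyldimethylsilyloxy)phenyl throughout.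
Assumption: the sense of induction in step 4 cannot be predicted in advance; the ligand enantiomer that gives (S)‑7 is used.

## Route

Step 1
Reactants: 1, 4‑bromophenol
Product: 2, (4‑bromophenoxy)(tert‑butyl)dimethylsilane
Conditions: TBSCl (1.1 equiv), imidazole (2 equiv), CH2Cl2, rt
Reagents that add atoms: tert‑butyldimethylsilyl chloride, CC(C)(C)[Si](C)(C)Cl
Why: Imidazole‑promoted O‑silylation masks the phenol so the bromide can be converted into a Grignard reagent; no stereocentre.

Step 2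
Reactants: 3, 4H‑pyran‑4‑one; 2
Product: 4, 2‑Ar‑4H‑pyran‑4‑one
Conditions: 2, Mg, THF → ArMgBr; 3, TBSOTf (1.05 equiv), CH2Cl2, −78 °C; add ArMgBr (1.05 equiv), −78 °C; then DDQ (1.2 equiv), −78 → 0 °C; aq NaHCO3
Reagents that add atoms: none (aryl group comes from 2; Mg, TBSOTf and DDQ are not retained)
Why: O‑Silylation gives the 4‑silyloxypyrylium triflate, the Grignard adds at C2 (nucleophilic addition to a pyrylium salt), and DDQ abstracts the doubly activated C2–H as hydride (dehydrogenation of a silyl dienol ether) so the ring re‑aromatises and loses the O‑silyl group on work‑up; no stereocentre.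

Step 3
Reactants: 5, 4‑(2‑bromoethyl)phenol
Product: 6, [4‑(2‑bromoethyl)phenoxy](tert‑butyl)dimethylsilane
Conditions: TBSCl (1.1 equiv), imidazole (2 equiv), CH2Cl2, 0 °C → rt
Reagents that add atoms: tert‑butyldimethylsilyl chloride, CC(C)(C)[Si](C)(C)Cl
Why: O‑Silylation under mild base (avoids spirodienone formation) gives a bromide suitable for Grignard formation; no stereocentre.

Step 4 (key step)
Reactants: 4; 6
Product: 7, (S)‑6‑Ar‑2‑[2‑(Ar)ethyl]‑2,3‑dihydro‑4H‑pyran‑4‑one
Conditions: 6, Mg, Et2O → RMgBr (1.5 equiv), added over 2 h to 4, CuBr·SMe2 (5 mol %), rev‑Josiphos (6 mol %, enantiomer per assumption), TMSCl (2 equiv), CH2Cl2, −78 °C; AcOH/MeOH at −78 °C, then 1 M HCl, 0 °C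
Reagents that add atoms: none (the arylethyl group comes from 6)
Why: Proposed new method: a chiral Cu(I)–diphosphine alkylcuprate adds 1,4 to the unsubstituted C6 of the γ‑pyrone (C2 is blocked by the aryl group; TMSCl traps the dienolate as the 4‑silyloxy‑2H‑pyran, and the cold acid quench converts it to the vinylogous ester before the 2H‑pyran can ring‑open), breaking the aromatic ring and setting the one reagent‑controlled stereocentre of the route by ligand control; the closest known reactions are Cu/Josiphos‑catalysed asymmetric conjugate addition of Grignard reagents to chromones and Lewis‑acid‑assisted Cu‑catalysed Grignard additions to 4‑quinolones and 4‑pyridones.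

Step 5
Reactants: 7
Product: 8, (2S,4R)‑6‑Ar‑2‑[2‑(Ar)ethyl]‑3,4‑dihydro‑2H‑pyran‑4‑yl acetate (2,4‑cis)
Conditions: DIBAL‑H (1.1 equiv), CH2Cl2, −78 °C; then pyridine, DMAP, Ac2O, −78 → −20 °C; Rochelle salt work‑up; used crude
Reagents that add atoms: acetic anhydride, CC(=O)OC(C)=O
Why: 1,2‑Reduction of the vinylogous ester carbonyl with in situ acetylation of the aluminium alkoxide (reductive acetylation) gives the glycal‑type allylic acetate; axial hydride attack gives mainly the cis isomer, but this centre is ionised in step 7 so its configuration is immaterial.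

Step 6
Reactants: 7
Product: 9, (2S,6S)‑6‑Ar‑2‑[2‑(Ar)ethyl]‑4‑[(dimethylphenylsilyl)oxy]‑3,6‑dihydro‑2H‑pyran (2,6‑cis)
Conditions: Cu(OAc)2·H2O (5 mol %), 1,2‑bis(diphenylphosphino)benzene (5 mol %), PhMe2SiH (1.3 equiv), toluene, 0 °C → rt; filtration through Et3N‑deactivated silica
Reagents that add atoms: dimethylphenylsilane, C[SiH](C)c1ccccc1
Why: Copper‑hydride 1,4‑hydrosilylation (Stryker–Lipshutz conjugate reduction) gives the regiodefined silyl enol ether directly; hydride adds axially to the aryl‑bearing carbon anti to the arylethyl group, giving the 2,6‑cis ring, which is also the thermodynamic isomer.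

Step 7
Reactants: 8 (1.0 equiv); 9 (1.3 equiv)
Product: 10, (2S,3R,6S)‑2‑Ar‑3‑{(2S,4S)‑6‑Ar‑2‑[2‑(Ar)ethyl]‑3,4‑dihydro‑2H‑pyran‑4‑yl}‑6‑[2‑(Ar)ethyl]tetrahydro‑4H‑pyran‑4‑one (THP all‑equatorial; dihydropyran 2,4‑trans)
Conditions: TMSOTf (0.2 equiv), 2,6‑di‑tert‑butyl‑4‑methylpyridine (0.3 equiv), 4 Å MS, CH2Cl2, −78 °C; Et3N, then aq NaHCO3
Reagents that add atoms: none
Why: Proposed new method: TMSOTf ionises 8 to a 6‑aryl‑2,3‑dihydropyrylium (vinylogous oxocarbenium) ion that the silyl enol ether attacks in a Mukaiyama‑type alkylation at C4 rather than at the fully substituted aryl‑bearing C6 (as flavylium ions react at C4), axially and trans to the C2 arylethyl group (the stereoelectronic preference seen in cuprate additions to 5‑substituted cyclohexenones) to set C3′, while 9 reacts anti to its neighbouring aryl group to set C3 trans to C2 (an epimerisable, thermodynamically favoured centre), and mismatched (S)/(R) pairings give a separable diastereomer so the ee of 10 exceeds that of 7; the closest known reactions are the carbon‑Ferrier reaction of glycal acetates with silyl enol ethers and C4 additions of silyl enol ethers to flavylium salts.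

Step 8
Reactants: 10
Product: 11, (2S,3S,4S,6S)‑2‑Ar‑3‑{(2S,4R)‑6‑Ar‑2‑[2‑(Ar)ethyl]‑3,4‑dihydro‑2H‑pyran‑4‑yl}‑6‑[2‑(Ar)ethyl]tetrahydro‑2H‑pyran‑4‑ol (same geometry as 10; the 4‑descriptor of the dihydropyran changes only through CIP priorities)
Conditions: L‑Selectride (1.5 equiv), THF, −78 °C; aq NH4Cl
Reagents that add atoms: none
Why: The bulky trialkylborohydride attacks the ring ketone from the equatorial direction (steric approach control), giving the axial C4 alcohol cis to the equatorial C3 substituent; the enol ether and silyl ethers are inert.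

Step 9
Reactants: 11
Product: 12, (2S,3S,4S,6S)‑3‑[(3S,5S,E)‑5‑hydroxy‑1,7‑bis(Ar)hept‑1‑en‑3‑yl]‑2‑Ar‑6‑[2‑(Ar)ethyl]tetrahydro‑2H‑pyran‑4‑ol (tetra‑O‑TBS blepharocalyxin C)
Conditions: BH3·THF (3 equiv), THF, 0 °C → rt; MeOH, 0 °C; then BF3·OEt2 (2 equiv), CH2Cl2, −40 → 0 °C; aq NaHCO3
Reagents that add atoms: none (hydrogen only)
Why: Hydroboration of the aryl enol ether (the only C=C in 11) places boron β to oxygen and hydrogen on the aryl‑bearing carbon by syn addition, and Lewis‑acid‑promoted anti β‑alkoxy elimination of the trans‑diequatorial β‑boryl ether opens the ring to the (E)‑styrene and releases the C5′ hydroxyl without touching any stereocentre.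

Step 10
Reactants: 12
Product: 13, blepharocalyxin C, (2S,3S,4S,6S)‑3‑[(3S,5S,E)‑5‑hydroxy‑1,7‑bis(4‑hydroxyphenyl)hept‑1‑en‑3‑yl]‑2‑(4‑hydroxyphenyl)‑6‑[2‑(4‑hydroxyphenyl)ethyl]tetrahydro‑2H‑pyran‑4‑ol
Conditions: TBAF (6 equiv), AcOH (6 equiv), THF, 0 °C → rt
Reagents that add atoms: none
Why: Fluoride cleaves the four aryl silyl ethers, and acetic acid buffering prevents phenoxide‑driven quinone‑methide opening of the 2‑aryl tetrahydropyran, so no stereocentre is at risk.

## Compound list

1 | 4‑bromophenol | Oc1ccc(Br)cc1 | starting material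
2 | (4‑bromophenoxy)(tert‑butyl)dimethylsilane | CC(C)(C)[Si](C)(C)Oc1ccc(Br)cc1 | intermediate
3 | 4H‑pyran‑4‑one | O=c1ccocc1 | starting material
4 | 2‑[4‑(TBSO)phenyl]‑4H‑pyran‑4‑one | CC(C)(C)[Si](C)(C)Oc1ccc(cc1)-c1cc(=O)cco1 | intermediate
5 | 4‑(2‑bromoethyl)phenol | Oc1ccc(CCBr)cc1 | starting material
6 | [4‑(2‑bromoethyl)phenoxy](tert‑butyl)dimethylsilane | CC(C)(C)[Si](C)(C)Oc1ccc(CCBr)cc1 | intermediate
7 | (S)‑6‑Ar‑2‑[2‑(Ar)ethyl]‑2,3‑dihydro‑4H‑pyran‑4‑one | O=C1C[C@H](CCc2ccc(O[Si](C)(C)C(C)(C)C)cc2)OC(c2ccc(O[Si](C)(C)C(C)(C)C)cc2)=C1 | intermediate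
8 | (2S,4R)‑6‑Ar‑2‑[2‑(Ar)ethyl]‑3,4‑dihydro‑2H‑pyran‑4‑yl acetate | CC(=O)O[C@@H]1C[C@H](CCc2ccc(O[Si](C)(C)C(C)(C)C)cc2)OC(c2ccc(O[Si](C)(C)C(C)(C)C)cc2)=C1 | intermediate
9 | (2S,6S)‑6‑Ar‑2‑[2‑(Ar)ethyl]‑4‑[(dimethylphenylsilyl)oxy]‑3,6‑dihydro‑2H‑pyran | C[Si](C)(c1ccccc1)OC1=C[C@@H](c2ccc(O[Si](C)(C)C(C)(C)C)cc2)O[C@@H](CCc2ccc(O[Si](C)(C)C(C)(C)C)cc2)C1 | intermediate
10 | coupled ketone (2S,3R,6S; dihydropyranyl 2S,4S) | CC(C)(C)[Si](C)(C)Oc1ccc(cc1)C1=C[C@H](C[C@@H](O1)CCc2ccc(O[Si](C)(C)C(C)(C)C)cc2)[C@@H]2[C@@H](c3ccc(O[Si](C)(C)C(C)(C)C)cc3)O[C@@H](CCc3ccc(O[Si](C)(C)C(C)(C)C)cc3)CC2=O | intermediate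
11 | axial alcohol (2S,3S,4S,6S; dihydropyranyl 2S,4R) | CC(C)(C)[Si](C)(C)Oc1ccc(cc1)C1=C[C@H](C[C@@H](O1)CCc2ccc(O[Si](C)(C)C(C)(C)C)cc2)[C@@H]2[C@@H](c3ccc(O[Si](C)(C)C(C)(C)C)cc3)O[C@@H](CCc3ccc(O[Si](C)(C)C(C)(C)C)cc3)C[C@@H]2O | intermediate
12 | tetra‑O‑TBS blepharocalyxin C | CC(C)(C)[Si](C)(C)Oc1ccc(/C=C/[C@H](C[C@@H](O)CCc2ccc(O[Si](C)(C)C(C)(C)C)cc2)[C@@H]2[C@@H](c3ccc(O[Si](C)(C)C(C)(C)C)cc3)O[C@@H](CCc3ccc(O[Si](C)(C)C(C)(C)C)cc3)C[C@@H]2O)cc1 | intermediate
13 | blepharocalyxin C | Oc1ccc(/C=C/[C@H](C[C@@H](O)CCc2ccc(O)cc2)[C@@H]2[C@@H](c3ccc(O)cc3)O[C@@H](CCc3ccc(O)cc3)C[C@@H]2O)cc1 | target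

## Step count and risk

Total steps: 10. Longest linear sequence: 8 (steps 1 → 2 → 4 → 5 → 7 → 8 → 9 → 10; steps 3 and 6 are side branches).

Steps most likely to fail:

1. **Step 4 (dearomative asymmetric alkylation).** Risks are 1,2‑addition, low ee, or erosion through electrocyclic opening of the 2H‑pyran dienolate. Fallback: change the nucleophile class and metal. Use Rh(I)/chiral‑diene‑catalysed 1,4‑addition of (E)‑2‑[4‑(TBSO)phenyl]vinylboronic acid to 4 (Hayashi–Miyaura), then hydrogenate the isolated styrenyl C=C (Wilkinson's catalyst) to reach 7.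

2. **Step 7 (enol ether / dihydropyrylium coupling).** Risks are attack at the aryl‑bearing carbon, loss of a proton from the cation to a 2H‑pyran, or modest facial selectivity. Fallback: build C3–C3′ by an aldol condensation / conjugate addition sequence. Trap the enolate from L‑Selectride reduction of 7 with (S)‑5‑Ar‑3‑(silyloxy)pentanal, dehydrate to the 3‑alkylidene tetrahydropyranone, and add (E)‑2‑Ar‑vinylboronic acid under chiral Rh–diene catalysis. C3′ is then set by the catalyst rather than by the cyclic cation, and C3 by thermodynamic protonation.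

3. **Step 9 (reductive opening of the aryl enol ether).** Risks are slow hydroboration of the hindered trisubstituted enol ether and BF3‑induced damage at the benzylic ether. Fallback: Ni(0)‑catalysed stereoretentive reductive cleavage of the C(sp2)–O bond (Wenkert‑type, Ni(cod)2/PCy3 with i‑PrMgCl as hydride donor), a transition‑metal C–O activation in place of hydroboration–elimination.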